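**Plan**
- Retrosynthetic cuts, in order: the 4'-O–prenyl bond, O1–C8a of the pyranone (ring C), C2–C3 (enolate acylation), and C4–C4a (aryllithium plus Weinreb amide).
- Enabling feature: O1 sits on C8a of ring A. C8a is the only unsubstituted carbon ortho to the C4 carbonyl and lies para to the C6 methoxy group, so a σ-complex at C8a is stabilised by C6–OMe and can rearomatise by losing a proton. No phenol or halogen is needed at that carbon.
- Forward: rings A and B are purchased. C4–C4a comes from MOM-directed ortho-lithiation and C2–C3 from a Claisen-type acylation. Ring C is the only ring formed, by ferrocene-mediated anodic dehydrogenative O1–C8a closure.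
- End game: pivalate off, prenyl on, three MOM groups off. The oxidisable prenyl ether never enters the electrolysis cell.
- Stereochemistry: none to set. The one sp3 centre on the way (C3 of the diketone) is labile and becomes sp2 on ring closure.

Key step: step 8

Remark: the target SMILES has no stereocentre and no stereogenic double bond, so it is one achiral compound and no enantioselective step is required. Flavone numbering (O1, C2–C8a, C1'–C6') is used for ring atoms throughout.

**Step 1**
Reactants: 1 2-methoxyresorcinol
Product: 2 2-methoxy-1,3-bis(methoxymethoxy)benzene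
Conditions: MOMCl (2.5 equiv), i-Pr2NEt (3 equiv), CH2Cl2, 0 °C to rt
Reagents that add atoms: chloromethyl methyl ether (MOMCl), COCCl
Why: Routine acetal protection of both phenols (Williamson-type O-alkylation under amine base) installs groups that later act as ortho-directing groups and as donors on ring A.

**Step 2**
Reactants: 3 methyl glycolate
Product: 4 methyl 2-(methoxymethoxy)acetate
Conditions: MOMCl (1.3 equiv), i-Pr2NEt (1.5 equiv), CH2Cl2, 0 °C to rt
Reagents that add atoms: chloromethyl methyl ether (MOMCl), COCCl
Why: O-Alkylation of the primary alcohol with MOMCl under amine base is routine and puts the future 3-O protecting group in place before any C–C bond is made.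

**Step 3**
Reactants: 4 methyl 2-(methoxymethoxy)acetate
Product: 5 N-methoxy-N-methyl-2-(methoxymethoxy)acetamide
Conditions: MeNH(OMe)·HCl (1.5 equiv), i-PrMgCl (3 equiv), THF, −20 to 0 °C
Reagents that add atoms: N,O-dimethylhydroxylamine hydrochloride, CNOC.Cl
Why: Aminolysis of the ester by the chloromagnesium amide of N,O-dimethylhydroxylamine is the standard ester-to-Weinreb-amide conversion and leaves the acetal untouched.

**Step 4**
Reactants: 2 2-methoxy-1,3-bis(methoxymethoxy)benzene; 5 N-methoxy-N-methyl-2-(methoxymethoxy)acetamide
Product: 7 1-[3-methoxy-2,4-bis(methoxymethoxy)phenyl]-2-(methoxymethoxy)ethan-1-one, via aryllithium 6 (not isolated)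
Conditions: n-BuLi (1.1 equiv), TMEDA, THF, 0 °C, 1 h; then 5, −78 to 0 °C; aq NH4Cl
Reagents that add atoms: none
Why: In this directed ortho-metalation the position between the two acetals is blocked by OMe, so a MOM group steers n-BuLi to the equivalent C4/C6 positions, and the chelated tetrahedral adduct of the Weinreb ketone synthesis prevents over-addition.

**Step 5**
Reactants: 8 4-hydroxybenzoic acid
Product: 9 4-(pivaloyloxy)benzoic acid
Conditions: PivCl (1.05 equiv), NaOH (2.1 equiv), H2O/acetone, 0 °C; then aq HCl to pH 2
Reagents that add atoms: pivaloyl chloride, CC(C)(C)C(=O)Cl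
Why: In this Schotten–Baumann acylation the phenoxide is by far the better nucleophile, any mixed anhydride at the carboxylate is hydrolysed back, and acidification precipitates the acid.

**Step 6**
Reactants: 9 4-(pivaloyloxy)benzoic acid
Product: 10 4-(pivaloyloxy)benzoyl chloride
Conditions: (COCl)2 (1.3 equiv), DMF (cat.), CH2Cl2, 0 °C to rt; evaporate and use crude
Reagents that add atoms: oxalyl chloride, O=C(Cl)C(=O)Cl
Why: Vilsmeier-type activation of the acid with oxalyl chloride and catalytic DMF gives the aroyl chloride without touching the hindered aryl ester, and only gases form alongside.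

**Step 7**
Reactants: 7 1-[3-methoxy-2,4-bis(methoxymethoxy)phenyl]-2-(methoxymethoxy)ethan-1-one; 10 4-(pivaloyloxy)benzoyl chloride
Product: 12 1-[3-methoxy-2,4-bis(methoxymethoxy)phenyl]-2-(methoxymethoxy)-3-[4-(pivaloyloxy)phenyl]propane-1,3-dione (racemic; the CH(OMOM) centre is configurationally labile), via lithium (Z)-enolate 11 (not isolated)
Conditions: LiHMDS (2.2 equiv), THF, −78 °C; then 10 (1.05 equiv), −78 to −10 °C; aq NH4Cl
Reagents that add atoms: none
Why: This is a Claisen-type C-acylation of a chelated α-alkoxy ketone enolate with an aroyl chloride (the intermolecular counterpart of the Baker–Venkataraman diketone synthesis), in which the second equivalent of base stores the product as its diketonate and lets any enol ester pass its acyl group to carbon, while the pivalate is inert at low temperature.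

**Step 8**
Reactants: 12 1-[3-methoxy-2,4-bis(methoxymethoxy)phenyl]-2-(methoxymethoxy)-3-[4-(pivaloyloxy)phenyl]propane-1,3-dione
Product: 13 6-methoxy-3,5,7-tris(methoxymethoxy)-4'-(pivaloyloxy)flavone
Conditions: undivided cell, RVC anode, Pt cathode, Cp2Fe (10 mol %), n-Bu4NBF4 (0.1 M), MeCN/HFIP 9:1, Ar, 50 °C, constant current, 2.2–2.5 F/mol
Reagents that add atoms: none
Why: Proposed new method: hexafluoroisopropoxide formed at the cathode deprotonates 12, ferrocenium regenerated at the anode removes one electron from the enolate, and the resulting captodative 2-alkoxy-1,3-dioxo radical, which cannot reach either arene through C3 (four-membered ring), bonds through the oxygen on C2 to C8a. The cyclohexadienyl radical so formed carries its spin on C4a (next to the C4 carbonyl), C6 (bearing OMe) and C8, so a second ferrocenium should oxidise it at once to an arenium ion held by the C6 methoxy group, loss of the C8a proton restores ring A, and the two hydrogens leave the cathode as H2. The closest known reaction types are the ferrocene-mediated anodic cyclisation of 1,3-dicarbonyl radicals onto arenes (C–C bond), the iron(III)-promoted enol-oxygen/aryl C–H closure of α-aryl β-dicarbonyl compounds to benzofurans para to an alkoxy group, and the anodic lactonisation of biaryl-2-carboxylic acids, whereas closure of a six-membered pyranone by an enol oxygen onto an aroyl ring has not been shown. Ring C closes by 6-endo-trig (ortho) attack on the C4a=C8a bond, no stereocentre is formed, and the labile C3 centre of 12 becomes sp2. The step needs ring A over ring B and C8a over C5 and C4a: only the adduct at C8a has a donor para to the new bond and a proton to lose, the ortho carbons of ring B lie meta to an electron-poor pivaloyloxy group, C5 is fully substituted, and the 5-exo spiro adduct at C4a is strained, cuts the carbonyl off from ring A and should revert. The mediator potential (about +0.4 V vs SCE) lies well below those of the trialkoxyaroyl ring, the MOM acetals, the C3 radical/cation couple and 13, which should suppress MOM loss from an arene radical cation, oxidation at C3 to the vicinal tricarbonyl level and over-oxidation, while HFIP as a non-nucleophilic proton source spares the pivalate.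

**Step 9**
Reactants: 13 6-methoxy-3,5,7-tris(methoxymethoxy)-4'-(pivaloyloxy)flavone
Product: 14 4'-hydroxy-6-methoxy-3,5,7-tris(methoxymethoxy)flavone
Conditions: K2CO3 (1.5 equiv), MeOH/THF 2:1, rt; aq NH4Cl
Reagents that add atoms: none
Why: Base-mediated methanolysis (transesterification) cleaves the activated aryl ester, while acetals, methyl ether and pyranone are inert to carbonate at room temperature, so only the 4'-phenol is freed.

**Step 10**
Reactants: 14 4'-hydroxy-6-methoxy-3,5,7-tris(methoxymethoxy)flavone; 15 prenyl bromide
Product: 16 6-methoxy-3,5,7-tris(methoxymethoxy)-4'-(3-methylbut-2-enyloxy)flavone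
Conditions: K2CO3 (2 equiv), 15 (1.2 equiv), DMF, rt
Reagents that add atoms: none
Why: This Williamson ether synthesis (SN2 at the primary allylic bromide) acts on the only free hydroxyl group of the molecule, so regioselectivity is settled by the protecting-group pattern.

**Step 11**
Reactants: 16 6-methoxy-3,5,7-tris(methoxymethoxy)-4'-(3-methylbut-2-enyloxy)flavone
Product: 17 3,5,7-trihydroxy-6-methoxy-4'-prenyloxyflavone
Conditions: HCl (ca. 0.5 M, from conc. aq HCl), MeOH/THF 3:1, rt to 35 °C, stopped at full conversion
Reagents that add atoms: none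
Why: Acid-catalysed transacetalisation moves the three formaldehyde acetals to methanol, and under dilute acid levelled by methanol the oxocarbenium route open to MOM ethers should be clearly faster than ionisation of the allylic aryl ether or protonation of its alkene, as used for MOM removal on prenylated phenols.

**Compound list**
1 | 2-methoxyresorcinol | COc1c(O)cccc1O | starting material
2 | 2-methoxy-1,3-bis(methoxymethoxy)benzene | COCOc1cccc(OCOC)c1OC | intermediate
3 | methyl glycolate | COC(=O)CO | starting material
4 | methyl 2-(methoxymethoxy)acetate | COCOCC(=O)OC | intermediate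
5 | N-methoxy-N-methyl-2-(methoxymethoxy)acetamide | COCOCC(=O)N(C)OC | intermediate
6 | [3-methoxy-2,4-bis(methoxymethoxy)phenyl]lithium (not isolated) | [Li]c1ccc(OCOC)c(OC)c1OCOC | intermediate
7 | 1-[3-methoxy-2,4-bis(methoxymethoxy)phenyl]-2-(methoxymethoxy)ethan-1-one | COCOCC(=O)c1ccc(OCOC)c(OC)c1OCOC | intermediate
8 | 4-hydroxybenzoic acid | O=C(O)c1ccc(O)cc1 | starting material
9 | 4-(pivaloyloxy)benzoic acid | CC(C)(C)C(=O)Oc1ccc(C(=O)O)cc1 | intermediate
10 | 4-(pivaloyloxy)benzoyl chloride | CC(C)(C)C(=O)Oc1ccc(C(=O)Cl)cc1 | intermediate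
11 | lithium (Z)-enolate of 7 (not isolated) | [Li]O/C(=C\OCOC)c1ccc(OCOC)c(OC)c1OCOC | intermediate
12 | 1-[3-methoxy-2,4-bis(methoxymethoxy)phenyl]-2-(methoxymethoxy)-3-[4-(pivaloyloxy)phenyl]propane-1,3-dione (racemic, labile centre) | COCOC(C(=O)c1ccc(OC(=O)C(C)(C)C)cc1)C(=O)c1ccc(OCOC)c(OC)c1OCOC | intermediate
13 | 6-methoxy-3,5,7-tris(methoxymethoxy)-4'-(pivaloyloxy)flavone | COCOc1c(-c2ccc(OC(=O)C(C)(C)C)cc2)oc2cc(OCOC)c(OC)c(OCOC)c2c1=O | intermediate
14 | 4'-hydroxy-6-methoxy-3,5,7-tris(methoxymethoxy)flavone | COCOc1c(-c2ccc(O)cc2)oc2cc(OCOC)c(OC)c(OCOC)c2c1=O | intermediate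
15 | prenyl bromide (1-bromo-3-methylbut-2-ene) | CC(C)=CCBr | starting material
16 | 6-methoxy-3,5,7-tris(methoxymethoxy)-4'-(3-methylbut-2-enyloxy)flavone | COCOc1c(-c2ccc(OCC=C(C)C)cc2)oc2cc(OCOC)c(OC)c(OCOC)c2c1=O | intermediate
17 | 3,5,7-trihydroxy-6-methoxy-4'-prenyloxyflavone (achiral) | COc1c(O)cc2oc(-c3ccc(OCC=C(C)C)cc3)c(O)c(=O)c2c1O | target

Total step count: 11. Longest linear sequence: 8 (steps 2, 3, 4, 7, 8, 9, 10, 11).

**Steps most likely to fail**

**Step 8 (new method).** The captodative radical may be too stabilised to attack the aroyl ring. In that case the charge would be consumed by reversible dimerisation at C3, by slow oxidation at C3 with loss of the acetal, or by spiro closure at C4a with dearomatisation of ring A.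

The fallback uses known chemistry and makes the same O1–C8a bond by substitution instead of C–H oxidation. It sets out from 2 and comes back at 13.
- Iridium-catalysed C–H borylation of 2 (B2pin2, [Ir(OMe)(cod)]2, dtbpy, THF, 80 °C) should strike the only unhindered C–H, para to the methoxy group. This gives 2-[4-methoxy-3,5-bis(methoxymethoxy)phenyl]-4,4,5,5-tetramethyl-1,3,2-dioxaborolane F1.
- Copper-catalysed iododeboronation (CuI, 1,10-phenanthroline, KI, MeOH/H2O, air) stays near neutral and spares the acetals. It gives 5-iodo-2-methoxy-1,3-bis(methoxymethoxy)benzene F2.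
- LDA (THF, −78 °C) removes the proton between iodine and OMOM to give [6-iodo-3-methoxy-2,4-bis(methoxymethoxy)phenyl]lithium F3. Amide 5 acylates this to 1-[6-iodo-3-methoxy-2,4-bis(methoxymethoxy)phenyl]-2-(methoxymethoxy)ethan-1-one F4.
- LiHMDS converts F4 into the lithium (Z)-enolate of the iodo ketone F5. Chloride 10 acylates it as in step 7 to 1-[6-iodo-3-methoxy-2,4-bis(methoxymethoxy)phenyl]-2-(methoxymethoxy)-3-[4-(pivaloyloxy)phenyl]propane-1,3-dione F6.
- Intramolecular Ullmann-type O-arylation of the enolate (CuI, 1,10-phenanthroline, K2CO3, DMF, 80 °C) closes ring C and delivers 13.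

**Step 11.** Ionisation of the allylic aryl ether, or protonation of its trisubstituted alkene followed by addition of methanol, may keep pace with cleavage of the slowest acetal at O7.

The fallback keeps the acid step away from the prenyl group. It sets out from 14 and comes back at 17.
- Allyl bromide with K2CO3 in DMF gives 4'-allyloxy-6-methoxy-3,5,7-tris(methoxymethoxy)flavone F7, whose unsubstituted allyl ether is stable to acid.
- HCl in MeOH at 50 °C removes the acetals to give 4'-allyloxy-3,5,7-trihydroxy-6-methoxyflavone F8.
- Olefin cross-metathesis with excess 2-methyl-2-butene (second-generation Grubbs catalyst, CH2Cl2, 40 °C, sealed vessel) turns the allyl ether into the prenyl ether and gives 17.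

**Step 7.** O-Acylation, double acylation, and proton transfer from the product to unreacted enolate may limit conversion to the diketone.

The fallback forms C2–C3 at the alcohol oxidation level. It sets out from 7 and comes back at 12.
- Commercial 4-hydroxybenzaldehyde is acylated (PivCl, Et3N, CH2Cl2) to 4-formylphenyl pivalate F9.
- Enolate 11, generated from 7 with LiHMDS at −78 °C, adds to F9 in an aldol reaction. The product is 3-hydroxy-1-[3-methoxy-2,4-bis(methoxymethoxy)phenyl]-2-(methoxymethoxy)-3-[4-(pivaloyloxy)phenyl]propan-1-one F10, a racemic mixture of diastereomers whose configuration does not matter.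
- Dess–Martin oxidation (CH2Cl2, NaHCO3, rt) gives 12.

**Further compounds**
F1 | step 8 | 2-[4-methoxy-3,5-bis(methoxymethoxy)phenyl]-4,4,5,5-tetramethyl-1,3,2-dioxaborolane | COCOc1cc(B2OC(C)(C)C(C)(C)O2)cc(OCOC)c1OC
F2 | step 8 | 5-iodo-2-methoxy-1,3-bis(methoxymethoxy)benzene | COCOc1cc(I)cc(OCOC)c1OC
F3 | step 8 | [6-iodo-3-methoxy-2,4-bis(methoxymethoxy)phenyl]lithium | [Li]c1c(I)cc(OCOC)c(OC)c1OCOC
F4 | step 8 | 1-[6-iodo-3-methoxy-2,4-bis(methoxymethoxy)phenyl]-2-(methoxymethoxy)ethan-1-one | COCOCC(=O)c1c(I)cc(OCOC)c(OC)c1OCOC
F5 | step 8 | lithium (Z)-enolate of the iodo ketone | [Li]O/C(=C\OCOC)c1c(I)cc(OCOC)c(OC)c1OCOC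
F6 | step 8 | 1-[6-iodo-3-methoxy-2,4-bis(methoxymethoxy)phenyl]-2-(methoxymethoxy)-3-[4-(pivaloyloxy)phenyl]propane-1,3-dione | COCOC(C(=O)c1ccc(OC(=O)C(C)(C)C)cc1)C(=O)c1c(I)cc(OCOC)c(OC)c1OCOC
F7 | step 11 | 4'-allyloxy-6-methoxy-3,5,7-tris(methoxymethoxy)flavone | COCOc1c(-c2ccc(OCC=C)cc2)oc2cc(OCOC)c(OC)c(OCOC)c2c1=O
F8 | step 11 | 4'-allyloxy-3,5,7-trihydroxy-6-methoxyflavone | COc1c(O)cc2oc(-c3ccc(OCC=C)cc3)c(O)c(=O)c2c1O
F9 | step 7 | 4-formylphenyl pivalate | CC(C)(C)C(=O)Oc1ccc(C=O)cc1
F10 | step 7 | 3-hydroxy-1-[3-methoxy-2,4-bis(methoxymethoxy)phenyl]-2-(methoxymethoxy)-3-[4-(pivaloyloxy)phenyl]propan-1-one (racemic diastereomer mixture) | COCOC(C(O)c1ccc(OC(=O)C(C)(C)C)cc1)C(=O)c1ccc(OCOC)c(OC)c1OCOC
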